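- Early times don't separate the charges: at 2.50 min Saturday's run reads 8.2% and Wednesday's 8.1%, but c(substrate) goes from 0.50 M to 1 M while c(second nucleophile) goes from 0.38 M to 0.75 M.
- I reckon instead with the fraction left. I leave this flask's charges as written; my decision is how long to sample it.

| flask | substrate | first nucleophile | second nucleophile | remark | time |
|---|---|---|---|---|---|
| Saturday's | 0.50 M | 0.30 M | 0.38 M | run made earlier |  |
| Monday's | 0.50 M | 0.30 M | 1.5 M | run made earlier |  |
| Wednesday's | 1 M | 0.30 M | 0.75 M | run made earlier |  |
| flask | 0.50 M | 0.300 M | 0.750 M |  | 1.0 h |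

- Saturday's (time / min: target / %): 2.50: 8.2; 6.00: 22.6; 15.0: 29.9; 30.0: 30.4; 80.0: 26.7
- Monday's (time / min: target / %): 2.50: 5.3; 6.00: 5.9; 15.0: 4.6; 30.0: 1.3; 80.0: 0.9
- Wednesday's (time / min: target / %): 2.50: 8.1; 6.00: 13.0; 15.0: 13.0; 30.0: 14.4; 80.0: 15.7

(readings scatter by 1 percentage point)

- the earlier runs were read with a standard deviation of 1 percentage point

- time, not beyond 1.0 h, at which the flask holds most target
- the amount of target, in percent of the substrate charged, at that time
- earliest time at which at least nineteen twentieths of that best amount are there
- latest time at which they still are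

- Monday's tail gives my clock. Between 15.0 min and 30.0 min, target falls from 4.6% to 1.3%. So λ, the fraction of what is left that goes per minute, reads 0.0842 min⁻¹, a half-life of 8.23 min.
- That lower reading stands against a scatter of 1 point, so λ is rough.
- If Monday's target comes from a slow feed, the rate-limiting step, and is lost faster, its tail follows the feed. I take it so, and e^(−λt) becomes my fraction of substrate left.
- The forecast puts the flask's peak at 0.2 h (0.13 h to 0.3 h) with 8.2% (6.5% to 10.5%), and the window from 0.14 h to 0.31 h. Its grounds include this: “Substrate is mostly consumed”.
- My clock differs: at 0.2 h about a third of the substrate remains. So I sample this flask out to 0.5 h.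

- The flask gives 14.1% at 0.177 h, open from 0.120 h to 0.254 h, against the forecast's 8.2%. At that best time the flask holds 38.4% substrate, more than target. My clock gives 40.9% for the same moment.

    substrate → intermediate (k = 0.0900 min⁻¹)
    second nucleophile + intermediate → other capture product (k = 430 M⁻¹ min⁻¹)
    substrate + intermediate → side product A (k = 0.720 M⁻¹ min⁻¹)
    intermediate → side product B (k = 0.530 min⁻¹)
    first nucleophile + intermediate → target (k = 990 M⁻¹ min⁻¹)
    second nucleophile + target → over-reaction product (k = 0.200 M⁻¹ min⁻¹)

- In the neighbour flask with 1.9 M of second nucleophile, λ carries no c(second nucleophile), so it gives 0.640% of the substrate left at 1.0 h. The computed neighbour flask holds 0.451% of it.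

(The data stem from a simulated flask for substances that don't exist; the scatter is artificial.)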